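## Retrosynthetic overview

1. Target ⇐ TES-protected diene **30**: Shi epoxidation, bromide opening and a bromonium-relayed chlorination install (S)-CHBr–CMe2Cl last.
2. Both side chains ⇐ 2-exo-allyl-3-endo-(3-hydroxypropyl)-7-oxanorbornane **21**: cross-metathesis, Sharpless epoxidation and methylenation give the vinyl carbinol; Wittig isopropylidenation gives the prenyl terminus.
3. Oxygen bridge (last ring formed) ⇐ phenylselenoetherification of 4-methylcyclohex-3-enol **17**; the C-2 chain then enters by exo radical allylation.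
4. Cyclohexenol **17** ⇐ keto acid **9**, obtained by oxidative scission of the enone ring (a temporary second carbocycle) of the Wieland–Miescher ketone.
5. Wieland–Miescher ketone ⇐ 2-methylcyclohexane-1,3-dione (the carbocycle, present from the start) + methyl vinyl ketone: intermolecular Michael addition builds the quaternary carbon, then a proline aldol sets its configuration.

Assumption: the SMILES is read as (3S)-5-[(1R,2S,3S,4S)-3-[(3S)-3-bromo-4-chloro-4-methylpentyl]-1,3-dimethyl-7-oxabicyclo[2.2.1]heptan-2-yl]-3-methylpent-1-en-3-ol (3-methyl and the C-2 chain exo, bromochloro chain endo); oxabicycle locants C-1 to C-4 are used throughout.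

## Route

Step 1
Reactants: 1 2-methylcyclohexane-1,3-dione; 2 methyl vinyl ketone
Product: 3 2-methyl-2-(3-oxobutyl)cyclohexane-1,3-dione
Conditions: Et3N (1 mol %), neat, 25 °C
Reagents that add atoms: none
Why: Intermolecular Michael addition of the 1,3-dione enolate to the enone forms the quaternary carbon (future C-3) and its bond to the future bromochloropentyl chain; the triketone is still achiral.

Step 2
Reactants: 3 2-methyl-2-(3-oxobutyl)cyclohexane-1,3-dione
Product: 5 (S)-Wieland–Miescher ketone [(8aS)-8a-methyl-3,4,8,8a-tetrahydronaphthalene-1,6(2H,7H)-dione], via cis-fused ketol 4 (not isolated)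
Conditions: L-proline (0.35 equiv), DMSO, 25 °C; recrystallisation (Et2O/hexane, −20 °C) to ≥98% ee
Reagents that add atoms: none
Why: The proline-enamine intramolecular aldol condensation (Hajos–Parrish–Eder–Sauer–Wiechert) differentiates the two enantiotopic ring carbonyls and fixes the quaternary centre as S, the ketol dehydrating in the flask.

Step 3
Reactants: 5 (S)-Wieland–Miescher ketone
Product: 6 (4aS,5S)-5-hydroxy-4a-methyl-4,4a,5,6,7,8-hexahydronaphthalen-2(3H)-one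
Conditions: NaBH4 (0.3 equiv), EtOH, −10 °C
Reagents that add atoms: none
Why: Chemoselective hydride reduction of the saturated ketone; axial attack anti to the axial angular methyl gives the equatorial alcohol cis to that methyl (5S), which becomes the C-4–O bond of the bridge.

Step 4
Reactants: 6 (4aS,5S)-5-hydroxy-4a-methyl-4,4a,5,6,7,8-hexahydronaphthalen-2(3H)-one
Product: 7 (4aS,5S)-5-[(tert-butyldimethylsilyl)oxy]-4a-methyl-4,4a,5,6,7,8-hexahydronaphthalen-2(3H)-one
Conditions: TBSCl, imidazole, DMF, 40 °C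
Reagents that add atoms: tert-butyldimethylsilyl chloride, C[Si](C)(Cl)C(C)(C)C
Why: Imidazole-promoted silylation masks the hydroxyl for the enolate chemistry; no stereocentre is touched.

Step 5
Reactants: 7 (4aS,5S)-5-[(tert-butyldimethylsilyl)oxy]-4a-methyl-4,4a,5,6,7,8-hexahydronaphthalen-2(3H)-one
Product: 9 3-[(1R,2S)-2-[(tert-butyldimethylsilyl)oxy]-1-methyl-6-oxocyclohexyl]propanoic acid, via 2-oxo acid 8 (not isolated)
Conditions: NaIO4, KMnO4 (cat.), K2CO3, t-BuOH/H2O, 25 °C; then acidify to pH 3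
Reagents that add atoms: sodium periodate, [Na+].[O-]I(=O)(=O)=O; water, O
Why: Lemieux–von Rudloff scission of the enone C=C gives the ring ketone and a 2-oxo acid that is cleaved further with loss of CO2, leaving a three-carbon acid chain on the untouched quaternary centre.

Step 6
Reactants: 9 3-[(1R,2S)-2-[(tert-butyldimethylsilyl)oxy]-1-methyl-6-oxocyclohexyl]propanoic acid
Product: 10 (2R,3S)-3-[(tert-butyldimethylsilyl)oxy]-2-(3-hydroxypropyl)-2-methylcyclohexan-1-one
Conditions: BH3·THF (1.1 equiv), THF, −10 → 0 °C; MeOH quench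
Reagents that add atoms: none
Why: Chemoselective borane reduction: the carboxylic acid (via its acyloxyborane) reacts much faster than the hindered α-quaternary ketone.

Step 7
Reactants: 10 (2R,3S)-3-[(tert-butyldimethylsilyl)oxy]-2-(3-hydroxypropyl)-2-methylcyclohexan-1-one
Product: 11 3-[(1R,2S)-2-[(tert-butyldimethylsilyl)oxy]-1-methyl-6-oxocyclohexyl]propyl pivalate
Conditions: t-BuCOCl, pyridine, DMAP (cat.), CH2Cl2, 0 °C
Reagents that add atoms: pivaloyl chloride, CC(C)(C)C(Cl)=O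
Why: Acylation of the primary alcohol gives an ester that survives amide bases and fluoride and deactivates the adjacent C–H toward hydrogen-atom transfer in the later radical step.

Step 8
Reactants: 11 3-[(1R,2S)-2-[(tert-butyldimethylsilyl)oxy]-1-methyl-6-oxocyclohexyl]propyl pivalate
Product: 13 3-[(1R,2S)-2-[(tert-butyldimethylsilyl)oxy]-1,5-dimethyl-6-oxocyclohexyl]propyl pivalate (C-5 epimers), via lithium enolate 12 (not isolated)
Conditions: LiN(iPr)2 (1.1 equiv), THF, −78 °C; MeI, −78 → −30 °C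
Reagents that add atoms: iodomethane, CI
Why: Kinetic enolate alkylation is regiospecific because the other α-carbon is quaternary; the new epimeric centre becomes sp2 in the next step.

Step 9
Reactants: 13 3-[(1R,2S)-2-[(tert-butyldimethylsilyl)oxy]-1,5-dimethyl-6-oxocyclohexyl]propyl pivalate
Product: 15 3-[(1R,6S)-6-[(tert-butyldimethylsilyl)oxy]-1,3-dimethyl-2-(trifluoromethanesulfonyloxy)cyclohex-2-en-1-yl]propyl pivalate, via potassium enolate 14 (not isolated)
Conditions: KN(SiMe3)2, THF, −78 → −40 °C; PhNTf2, −78 → 0 °C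
Reagents that add atoms: N-phenylbis(trifluoromethanesulfonimide), FC(F)(F)S(=O)(=O)N(c1ccccc1)S(=O)(=O)C(F)(F)F
Why: Removal of the only remaining α-hydrogen gives the tetrasubstituted enolate, which is trapped on oxygen (enol triflation).

Step 10
Reactants: 15 3-[(1R,6S)-6-[(tert-butyldimethylsilyl)oxy]-1,3-dimethyl-2-(trifluoromethanesulfonyloxy)cyclohex-2-en-1-yl]propyl pivalate
Product: 16 3-[(1S,6S)-6-[(tert-butyldimethylsilyl)oxy]-1,3-dimethylcyclohex-2-en-1-yl]propyl pivalate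
Conditions: Pd(OAc)2 (5 mol %), PPh3 (10 mol %), HCO2H, Bu3N, DMF, 60 °C
Reagents that add atoms: none
Why: Palladium-catalysed formate reduction of the vinyl triflate replaces OTf by H without moving the double bond.

Step 11
Reactants: 16 3-[(1S,6S)-6-[(tert-butyldimethylsilyl)oxy]-1,3-dimethylcyclohex-2-en-1-yl]propyl pivalate
Product: 17 3-[(1S,6S)-6-hydroxy-1,3-dimethylcyclohex-2-en-1-yl]propyl pivalate
Conditions: Bu4NF, THF, 50 °C
Reagents that add atoms: none
Why: Fluoride desilylation frees the homoallylic hydroxyl while the hindered pivalate stays on.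

Step 12
Reactants: 17 3-[(1S,6S)-6-hydroxy-1,3-dimethylcyclohex-2-en-1-yl]propyl pivalate
Product: 18 3-[(1R,4S)-1,3-dimethyl-2-endo-(phenylselanyl)-7-oxabicyclo[2.2.1]heptan-3-yl]propyl pivalate
Conditions: PhSeCl, pyridine, CH2Cl2, −78 → −20 °C
Reagents that add atoms: benzeneselenenyl chloride, Cl[Se]c1ccccc1
Why: Phenylselenoetherification is an anti addition in which the hydroxyl can only reach the methyl-bearing alkene carbon (also the Markovnikov site), so the bridge closes with C-1 fixed as R by the existing carbinol centre and PhSe endo at C-2.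

Step 13
Reactants: 18 3-[(1R,4S)-1,3-dimethyl-2-endo-(phenylselanyl)-7-oxabicyclo[2.2.1]heptan-3-yl]propyl pivalate
Product: 20 3-[(1R,2S,3S,4S)-1,3-dimethyl-2-(prop-2-en-1-yl)-7-oxabicyclo[2.2.1]heptan-3-yl]propyl pivalate, via C-2 radical 19 (not isolated)
Conditions: CH2=CHCH2SnBu3 (4 equiv), AIBN (0.2 equiv), benzene, 80 °C
Reagents that add atoms: allyltributylstannane, C=CC[Sn](CCCC)(CCCC)CCCC
Why: Keck radical allylation: the planar C-2 radical is trapped on the open exo face (syn to the oxygen bridge, anti to the endo chain on C-3), setting C-2 as S with the new chain exo.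

Step 14
Reactants: 20 3-[(1R,2S,3S,4S)-1,3-dimethyl-2-(prop-2-en-1-yl)-7-oxabicyclo[2.2.1]heptan-3-yl]propyl pivalate
Product: 21 3-[(1R,2S,3S,4S)-1,3-dimethyl-2-(prop-2-en-1-yl)-7-oxabicyclo[2.2.1]heptan-3-yl]propan-1-ol
Conditions: iBu2AlH (2.5 equiv), CH2Cl2, −78 °C; aq. KNaC4H4O6 work-up
Reagents that add atoms: none
Why: Reductive cleavage of the pivalate by hydride; alkene and ether are inert.

Step 15
Reactants: 21 3-[(1R,2S,3S,4S)-1,3-dimethyl-2-(prop-2-en-1-yl)-7-oxabicyclo[2.2.1]heptan-3-yl]propan-1-ol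
Product: 22 methyl (2E)-4-[(1R,2S,3S,4S)-3-(3-hydroxypropyl)-1,3-dimethyl-7-oxabicyclo[2.2.1]heptan-2-yl]-2-methylbut-2-enoate
Conditions: methyl methacrylate (10 equiv), second-generation Hoveyda–Grubbs catalyst RuCl2(H2IMes)(=CH-C6H4-2-OiPr) (5 mol %), CH2Cl2, 40 °C
Reagents that add atoms: methyl methacrylate, C=C(C)C(=O)OC
Why: Olefin cross-metathesis of the reactive terminal alkene with the electron-poor 1,1-disubstituted methacrylate gives the trisubstituted enoate, the E isomer being strongly favoured.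

Step 16
Reactants: 22 methyl (2E)-4-[(1R,2S,3S,4S)-3-(3-hydroxypropyl)-1,3-dimethyl-7-oxabicyclo[2.2.1]heptan-2-yl]-2-methylbut-2-enoate
Product: 23 methyl (2E)-4-[(1R,2S,3S,4S)-1,3-dimethyl-3-(3-oxopropyl)-7-oxabicyclo[2.2.1]heptan-2-yl]-2-methylbut-2-enoate
Conditions: Dess–Martin periodinane, NaHCO3, CH2Cl2, 0 → 25 °C
Reagents that add atoms: none
Why: Dess–Martin oxidation takes the primary alcohol to the aldehyde under buffered, non-epimerising conditions.

Step 17
Reactants: 23 methyl (2E)-4-[(1R,2S,3S,4S)-1,3-dimethyl-3-(3-oxopropyl)-7-oxabicyclo[2.2.1]heptan-2-yl]-2-methylbut-2-enoate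
Product: 24 methyl (2E)-4-[(1R,2S,3S,4S)-1,3-dimethyl-3-(4-methylpent-3-en-1-yl)-7-oxabicyclo[2.2.1]heptan-2-yl]-2-methylbut-2-enoate
Conditions: iPrPPh3I (1.15 equiv), n-BuLi, THF, 0 °C; then 23, −78 → 0 °C
Reagents that add atoms: isopropyltriphenylphosphonium iodide, CC(C)[P+](c1ccccc1)(c1ccccc1)c1ccccc1.[I-]
Why: Wittig olefination with the non-stabilised isopropylidene ylide at low temperature takes the aldehyde in preference to the hindered enoate and gives the terminal trisubstituted alkene (no geometry issue).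

Step 18
Reactants: 24 methyl (2E)-4-[(1R,2S,3S,4S)-1,3-dimethyl-3-(4-methylpent-3-en-1-yl)-7-oxabicyclo[2.2.1]heptan-2-yl]-2-methylbut-2-enoate
Product: 25 (2E)-4-[(1R,2S,3S,4S)-1,3-dimethyl-3-(4-methylpent-3-en-1-yl)-7-oxabicyclo[2.2.1]heptan-2-yl]-2-methylbut-2-en-1-ol
Conditions: iBu2AlH (3 equiv), CH2Cl2, −78 °C
Reagents that add atoms: none
Why: 1,2-Reduction of the unsaturated ester gives the (E)-allylic alcohol and leaves the isolated alkene alone.

Step 19
Reactants: 25 (2E)-4-[(1R,2S,3S,4S)-1,3-dimethyl-3-(4-methylpent-3-en-1-yl)-7-oxabicyclo[2.2.1]heptan-2-yl]-2-methylbut-2-en-1-ol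
Product: 26 [(2R,3R)-3-{[(1R,2S,3S,4S)-1,3-dimethyl-3-(4-methylpent-3-en-1-yl)-7-oxabicyclo[2.2.1]heptan-2-yl]methyl}-2-methyloxiran-2-yl]methanol
Conditions: Ti(OiPr)4 (10 mol %), D-(−)-diethyl tartrate (12 mol %), t-BuOOH (2 equiv), 4 Å sieves, CH2Cl2, −20 °C
Reagents that add atoms: tert-butyl hydroperoxide, CC(C)(C)OO
Why: Sharpless asymmetric epoxidation: the titanium tartrate bound to the allylic hydroxyl delivers oxygen to one face, which with D-(−)-tartrate gives the (2R,3R)-epoxide (the future carbinol carbon) and spares the non-allylic alkene.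

Step 20
Reactants: 26 [(2R,3R)-3-{[(1R,2S,3S,4S)-1,3-dimethyl-3-(4-methylpent-3-en-1-yl)-7-oxabicyclo[2.2.1]heptan-2-yl]methyl}-2-methyloxiran-2-yl]methanol
Product: 27 (2S)-4-[(1R,2S,3S,4S)-1,3-dimethyl-3-(4-methylpent-3-en-1-yl)-7-oxabicyclo[2.2.1]heptan-2-yl]-2-methylbutane-1,2-diol
Conditions: LiAlH4, THF, 0 → 25 °C
Reagents that add atoms: none
Why: SN2 hydride opening occurs at the secondary epoxide carbon (the other is fully substituted), so the tertiary C–O stereocentre is retained in the 1,2-diol.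

Step 21
Reactants: 27 (2S)-4-[(1R,2S,3S,4S)-1,3-dimethyl-3-(4-methylpent-3-en-1-yl)-7-oxabicyclo[2.2.1]heptan-2-yl]-2-methylbutane-1,2-diol
Product: 28 (2S)-4-[(1R,2S,3S,4S)-1,3-dimethyl-3-(4-methylpent-3-en-1-yl)-7-oxabicyclo[2.2.1]heptan-2-yl]-2-hydroxy-2-methylbutanal
Conditions: TEMPO (10 mol %), PhI(OAc)2 (1.2 equiv), CH2Cl2, 25 °C
Reagents that add atoms: none
Why: TEMPO-catalysed oxidation takes only the primary alcohol to the aldehyde, since the tertiary alcohol cannot be oxidised.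

Step 22
Reactants: 28 (2S)-4-[(1R,2S,3S,4S)-1,3-dimethyl-3-(4-methylpent-3-en-1-yl)-7-oxabicyclo[2.2.1]heptan-2-yl]-2-hydroxy-2-methylbutanal
Product: 29 (3S)-5-[(1R,2S,3S,4S)-1,3-dimethyl-3-(4-methylpent-3-en-1-yl)-7-oxabicyclo[2.2.1]heptan-2-yl]-3-methylpent-1-en-3-ol
Conditions: Ph3PCH3Br (3 equiv), KOtBu, THF, 0 °C; then 28, 0 → 25 °C
Reagents that add atoms: methyltriphenylphosphonium bromide, C[P+](c1ccccc1)(c1ccccc1)c1ccccc1.[Br-]
Why: Wittig methylenation (excess ylide tolerates the free hydroxyl as its alkoxide) turns the formyl carbon into the vinyl group, completing the (S)-tertiary allylic alcohol.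

Step 23
Reactants: 29 (3S)-5-[(1R,2S,3S,4S)-1,3-dimethyl-3-(4-methylpent-3-en-1-yl)-7-oxabicyclo[2.2.1]heptan-2-yl]-3-methylpent-1-en-3-ol
Product: 30 triethylsilyl ether of 29
Conditions: Et3SiOTf, 2,6-lutidine, CH2Cl2, −78 → 0 °C
Reagents that add atoms: triethylsilyl trifluoromethanesulfonate, CC[Si](CC)(CC)OS(=O)(=O)C(F)(F)F
Why: Silylation with the silyl triflate protects the hindered tertiary allylic alcohol so that the halogenation steps see a single free hydroxyl.

Step 24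
Reactants: 30 triethylsilyl ether of 29
Product: 31 triethylsilyl ether carrying a 2-[(2R)-3,3-dimethyloxiran-2-yl]ethyl chain on C-3
Conditions: D-fructose-derived Shi ketone (0.3 equiv), KHSO5 (as 2KHSO5·KHSO4·K2SO4), K2CO3, Bu4NHSO4 (cat.), MeCN/CH2(OMe)2/aq. Na2B4O7 buffer, 0 °C
Reagents that add atoms: potassium peroxymonosulfate, [K+].[O-]S(=O)(=O)OO
Why: Shi asymmetric epoxidation (chiral dioxirane, spiro transition state) takes the electron-rich trisubstituted alkene in preference to the vinyl group and, with the D-fructose-derived ketone, gives the (R)-epoxide.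

Step 25
Reactants: 31 triethylsilyl ether carrying a 2-[(2R)-3,3-dimethyloxiran-2-yl]ethyl chain on C-3
Product: 32 triethylsilyl ether carrying a (3R)-4-bromo-3-hydroxy-4-methylpentyl chain on C-3
Conditions: LiBr, AcOH, THF, 0 → 25 °C
Reagents that add atoms: lithium bromide, [Li+].[Br-]
Why: Acid-assisted anti opening of the epoxide by bromide at the tertiary carbon (Markovnikov) gives the bromohydrin without touching the secondary C–O centre.

Step 26
Reactants: 32 triethylsilyl ether carrying a (3R)-4-bromo-3-hydroxy-4-methylpentyl chain on C-3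
Product: 35 O-triethylsilyl derivative of the target, via chlorosulfite 33 (not isolated), via bromonium chloride 34 (not isolated)
Conditions: SOCl2, 2,6-lutidine, BnEt3NCl, CH2Cl2, −40 → 0 °C
Reagents that add atoms: thionyl chloride, O=S(Cl)Cl
Why: Deoxychlorination with neighbouring-group participation (Winstein type): the β-bromine displaces the chlorosulfite with inversion to give a bromonium ion that chloride opens at the tertiary carbon, leaving (S)-CHBr next to CMe2Cl.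

Step 27
Reactants: 35 O-triethylsilyl derivative of the target
Product: 36 target
Conditions: HF·pyridine, pyridine, THF, 0 °C
Reagents that add atoms: none
Why: Buffered fluoride desilylation frees the tertiary allylic alcohol without eliminating or substituting the vicinal bromochloride.

## Compound list

1 | 2-methylcyclohexane-1,3-dione | CC1C(=O)CCCC1=O | starting material
2 | methyl vinyl ketone (but-3-en-2-one) | CC(=O)C=C | starting material
3 | 2-methyl-2-(3-oxobutyl)cyclohexane-1,3-dione (achiral) | CC(=O)CCC1(C)C(=O)CCCC1=O | intermediate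
4 | (4aS,8aS)-4a-hydroxy-8a-methyloctahydronaphthalene-1,6-dione, cis-fused ketol (not isolated) | C[C@]12CCC(=O)C[C@@]1(O)CCCC2=O | intermediate
5 | (S)-Wieland–Miescher ketone, (8aS)-8a-methyl-3,4,8,8a-tetrahydronaphthalene-1,6(2H,7H)-dione | C[C@]12CCC(=O)C=C1CCCC2=O | intermediate
6 | (4aS,5S)-5-hydroxy-4a-methyl-4,4a,5,6,7,8-hexahydronaphthalen-2(3H)-one (OH cis to angular methyl) | C[C@]12CCC(=O)C=C1CCC[C@@H]2O | intermediate
7 | (4aS,5S)-5-[(tert-butyldimethylsilyl)oxy]-4a-methyl-4,4a,5,6,7,8-hexahydronaphthalen-2(3H)-one | C[C@]12CCC(=O)C=C1CCC[C@@H]2O[Si](C)(C)C(C)(C)C | intermediate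
8 | 4-[(1R,2S)-2-[(tert-butyldimethylsilyl)oxy]-1-methyl-6-oxocyclohexyl]-2-oxobutanoic acid (not isolated) | C[C@]1(CCC(=O)C(=O)O)C(=O)CCC[C@@H]1O[Si](C)(C)C(C)(C)C | intermediate
9 | 3-[(1R,2S)-2-[(tert-butyldimethylsilyl)oxy]-1-methyl-6-oxocyclohexyl]propanoic acid | C[C@]1(CCC(=O)O)C(=O)CCC[C@@H]1O[Si](C)(C)C(C)(C)C | intermediate
10 | (2R,3S)-3-[(tert-butyldimethylsilyl)oxy]-2-(3-hydroxypropyl)-2-methylcyclohexan-1-one | C[C@]1(CCCO)C(=O)CCC[C@@H]1O[Si](C)(C)C(C)(C)C | intermediate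
11 | 3-[(1R,2S)-2-[(tert-butyldimethylsilyl)oxy]-1-methyl-6-oxocyclohexyl]propyl pivalate | C[C@]1(CCCOC(=O)C(C)(C)C)C(=O)CCC[C@@H]1O[Si](C)(C)C(C)(C)C | intermediate
12 | lithium enolate of 11, enolised toward the ring CH2 (not isolated) | [Li+].C[C@]1(CCCOC(=O)C(C)(C)C)C([O-])=CCC[C@@H]1O[Si](C)(C)C(C)(C)C | intermediate
13 | 3-[(1R,2S)-2-[(tert-butyldimethylsilyl)oxy]-1,5-dimethyl-6-oxocyclohexyl]propyl pivalate (C-5 epimers) | C[C@]1(CCCOC(=O)C(C)(C)C)C(=O)C(C)CC[C@@H]1O[Si](C)(C)C(C)(C)C | intermediate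
14 | potassium enolate of 13, tetrasubstituted (not isolated) | [K+].C[C@]1(CCCOC(=O)C(C)(C)C)C([O-])=C(C)CC[C@@H]1O[Si](C)(C)C(C)(C)C | intermediate
15 | 3-[(1R,6S)-6-[(tert-butyldimethylsilyl)oxy]-1,3-dimethyl-2-(trifluoromethanesulfonyloxy)cyclohex-2-en-1-yl]propyl pivalate | C[C@]1(CCCOC(=O)C(C)(C)C)C(OS(=O)(=O)C(F)(F)F)=C(C)CC[C@@H]1O[Si](C)(C)C(C)(C)C | intermediate
16 | 3-[(1S,6S)-6-[(tert-butyldimethylsilyl)oxy]-1,3-dimethylcyclohex-2-en-1-yl]propyl pivalate | C[C@]1(CCCOC(=O)C(C)(C)C)C=C(C)CC[C@@H]1O[Si](C)(C)C(C)(C)C | intermediate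
17 | 3-[(1S,6S)-6-hydroxy-1,3-dimethylcyclohex-2-en-1-yl]propyl pivalate (OH cis to the 1-methyl) | C[C@]1(CCCOC(=O)C(C)(C)C)C=C(C)CC[C@@H]1O | intermediate
18 | 3-[(1R,4S)-1,3-dimethyl-2-endo-(phenylselanyl)-7-oxabicyclo[2.2.1]heptan-3-yl]propyl pivalate (3-methyl exo, chain endo) | c1ccccc1[Se][C@@H]1[C@](C)(CCCOC(=O)C(C)(C)C)[C@@H]2CC[C@@]1(C)O2 | intermediate
19 | C-2 radical derived from 18 (not isolated) | [CH]1[C@](C)(CCCOC(=O)C(C)(C)C)[C@@H]2CC[C@@]1(C)O2 | intermediate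
20 | 3-[(1R,2S,3S,4S)-1,3-dimethyl-2-(prop-2-en-1-yl)-7-oxabicyclo[2.2.1]heptan-3-yl]propyl pivalate (allyl exo) | C=CC[C@H]1[C@](C)(CCCOC(=O)C(C)(C)C)[C@@H]2CC[C@@]1(C)O2 | intermediate
21 | 3-[(1R,2S,3S,4S)-1,3-dimethyl-2-(prop-2-en-1-yl)-7-oxabicyclo[2.2.1]heptan-3-yl]propan-1-ol | C=CC[C@H]1[C@](C)(CCCO)[C@@H]2CC[C@@]1(C)O2 | intermediate
22 | methyl (2E)-4-[(1R,2S,3S,4S)-3-(3-hydroxypropyl)-1,3-dimethyl-7-oxabicyclo[2.2.1]heptan-2-yl]-2-methylbut-2-enoate | COC(=O)/C(C)=C/C[C@H]1[C@](C)(CCCO)[C@@H]2CC[C@@]1(C)O2 | intermediate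
23 | methyl (2E)-4-[(1R,2S,3S,4S)-1,3-dimethyl-3-(3-oxopropyl)-7-oxabicyclo[2.2.1]heptan-2-yl]-2-methylbut-2-enoate | COC(=O)/C(C)=C/C[C@H]1[C@](C)(CCC=O)[C@@H]2CC[C@@]1(C)O2 | intermediate
24 | methyl (2E)-4-[(1R,2S,3S,4S)-1,3-dimethyl-3-(4-methylpent-3-en-1-yl)-7-oxabicyclo[2.2.1]heptan-2-yl]-2-methylbut-2-enoate | COC(=O)/C(C)=C/C[C@H]1[C@](C)(CCC=C(C)C)[C@@H]2CC[C@@]1(C)O2 | intermediate
25 | (2E)-4-[(1R,2S,3S,4S)-1,3-dimethyl-3-(4-methylpent-3-en-1-yl)-7-oxabicyclo[2.2.1]heptan-2-yl]-2-methylbut-2-en-1-ol | OC/C(C)=C/C[C@H]1[C@](C)(CCC=C(C)C)[C@@H]2CC[C@@]1(C)O2 | intermediate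
26 | [(2R,3R)-3-{[(1R,2S,3S,4S)-1,3-dimethyl-3-(4-methylpent-3-en-1-yl)-7-oxabicyclo[2.2.1]heptan-2-yl]methyl}-2-methyloxiran-2-yl]methanol | OC[C@@]3(C)O[C@@H]3C[C@H]1[C@](C)(CCC=C(C)C)[C@@H]2CC[C@@]1(C)O2 | intermediate
27 | (2S)-4-[(1R,2S,3S,4S)-1,3-dimethyl-3-(4-methylpent-3-en-1-yl)-7-oxabicyclo[2.2.1]heptan-2-yl]-2-methylbutane-1,2-diol | OC[C@@](C)(O)CC[C@H]1[C@](C)(CCC=C(C)C)[C@@H]2CC[C@@]1(C)O2 | intermediate
28 | (2S)-4-[(1R,2S,3S,4S)-1,3-dimethyl-3-(4-methylpent-3-en-1-yl)-7-oxabicyclo[2.2.1]heptan-2-yl]-2-hydroxy-2-methylbutanal | O=C[C@@](C)(O)CC[C@H]1[C@](C)(CCC=C(C)C)[C@@H]2CC[C@@]1(C)O2 | intermediate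
29 | (3S)-5-[(1R,2S,3S,4S)-1,3-dimethyl-3-(4-methylpent-3-en-1-yl)-7-oxabicyclo[2.2.1]heptan-2-yl]-3-methylpent-1-en-3-ol | C=C[C@@](C)(O)CC[C@H]1[C@](C)(CCC=C(C)C)[C@@H]2CC[C@@]1(C)O2 | intermediate
30 | triethylsilyl ether of 29 | C=C[C@@](C)(O[Si](CC)(CC)CC)CC[C@H]1[C@](C)(CCC=C(C)C)[C@@H]2CC[C@@]1(C)O2 | intermediate
31 | triethylsilyl ether with a 2-[(2R)-3,3-dimethyloxiran-2-yl]ethyl chain on C-3 | C=C[C@@](C)(O[Si](CC)(CC)CC)CC[C@H]1[C@](C)(CC[C@H]3OC3(C)C)[C@@H]2CC[C@@]1(C)O2 | intermediate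
32 | triethylsilyl ether with a (3R)-4-bromo-3-hydroxy-4-methylpentyl chain on C-3 | C=C[C@@](C)(O[Si](CC)(CC)CC)CC[C@H]1[C@](C)(CC[C@@H](O)C(C)(C)Br)[C@@H]2CC[C@@]1(C)O2 | intermediate
33 | chlorosulfite ester of 32 (not isolated) | C=C[C@@](C)(O[Si](CC)(CC)CC)CC[C@H]1[C@](C)(CC[C@@H](OS(=O)Cl)C(C)(C)Br)[C@@H]2CC[C@@]1(C)O2 | intermediate
34 | bromonium chloride bridging C-3' and C-4' of the chain (not isolated) | C=C[C@@](C)(O[Si](CC)(CC)CC)CC[C@H]1[C@](C)(CC[C@@H]3[Br+]C3(C)C)[C@@H]2CC[C@@]1(C)O2.[Cl-] | intermediate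
35 | O-triethylsilyl derivative of the target | C=C[C@@](C)(O[Si](CC)(CC)CC)CC[C@H]1[C@](C)(CC[C@H](Br)C(C)(C)Cl)[C@@H]2CC[C@@]1(C)O2 | intermediate
36 | (3S)-5-[(1R,2S,3S,4S)-3-[(3S)-3-bromo-4-chloro-4-methylpentyl]-1,3-dimethyl-7-oxabicyclo[2.2.1]heptan-2-yl]-3-methylpent-1-en-3-ol | C=C[C@@](C)(O)CC[C@H]1[C@](C)(CC[C@H](Br)C(C)(C)Cl)[C@@H]2CC[C@@]1(C)O2 | target

## Step count and risks

Total step count: 27. Longest linear sequence: 27 steps (fully linear from 1 and 2).

The three steps most likely to fail: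

Step 12 (closing the strained bridged ether). The selenoetherification may stall or give chloroselenide adducts. The fallback sets out from 17 and returns at 20. Hydroxyl-directed epoxidation of 17 (VO(acac)2, t-BuOOH, CH2Cl2) gives the cis-epoxy alcohol F1. Catalytic p-TsOH in CH2Cl2 then opens the epoxide at its tertiary carbon with the transannular hydroxyl, giving the 2-exo-hydroxy-7-oxabicycle F2. PhOC(S)Cl with pyridine and DMAP converts it into the phenyl thionocarbonate F3, which undergoes the same tin-mediated radical allylation (CH2=CHCH2SnBu3, AIBN, benzene, 80 °C) to give 20.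

Step 13 (radical allylation at a carbon flanked by two quaternary centres). The exo:endo ratio may be low, or hydrogen-atom transfer from the side chain may compete. The fallback forms the C-2–carbon bond by a sigmatropic shift instead; it sets out from 16 and returns at 20. Allylic oxidation of 16 at the ring CH2 next to the methyl-bearing alkene carbon (CrO3, 3,5-dimethylpyrazole, CH2Cl2, −20 °C) gives the enone F4. Reduction with BH3·SMe2 and (S)-2-methyl-CBS-oxazaborolidine gives the (R)-allylic alcohol F5, with OH cis to the silyloxy group. Johnson–Claisen rearrangement (MeC(OEt)3, cat. EtCO2H, xylene, 140 °C) transfers that C–O configuration suprafacially to the new C–C bond, giving the ester F6 with the alkene transposed. Aqueous HF in MeCN gives the hydroxy ester F7, and PhSeCl/pyridine closes the bridge to the selenide F8. Bu3SnH/AIBN gives the bicyclic ester F9; iBu2AlH (1.1 equiv, −78 °C, the pivalate reacting more slowly) gives the aldehyde F10; and Ph3P=CH2 gives 20.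

Step 26 (chlorination with 1,2-bromine shift). Elimination to an allylic bromide, or bromonium transfer to the vinyl group, may compete. The fallback installs the halogens in the opposite order; it sets out from 31 and returns at 35. Pyridinium chloride in CH2Cl2 at 0 °C opens the epoxide at the tertiary carbon to the chlorohydrin F11 (tertiary chloride, secondary R alcohol). An Appel bromination (PPh3, CBr4, 2,6-lutidine, CH2Cl2, 0 → 25 °C) then replaces the secondary hydroxyl by bromide with SN2 inversion to give 35. This fallback is itself uncertain: substitution at a carbon next to CMe2Cl is slow and chlorine participation could scramble the halogens.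

## Further compounds

F1 | step 12 | 3-[(1R,2S)-2-hydroxy-1-methyl-5,6-epoxy-5-methylcyclohexyl]propyl pivalate, epoxide cis to OH | C[C@]1(CCCOC(=O)C(C)(C)C)[C@@H]3O[C@]3(C)CC[C@@H]1O
F2 | step 12 | 3-[(1R,4S)-2-exo-hydroxy-1,3-dimethyl-7-oxabicyclo[2.2.1]heptan-3-yl]propyl pivalate | O[C@H]1[C@](C)(CCCOC(=O)C(C)(C)C)[C@@H]2CC[C@@]1(C)O2
F3 | step 12 | O-phenyl thionocarbonate of F2 | S=C(Oc1ccccc1)O[C@H]1[C@](C)(CCCOC(=O)C(C)(C)C)[C@@H]2CC[C@@]1(C)O2
F4 | step 13 | 3-[(1S,6S)-6-[(tert-butyldimethylsilyl)oxy]-1,3-dimethyl-4-oxocyclohex-2-en-1-yl]propyl pivalate | C[C@]1(CCCOC(=O)C(C)(C)C)C=C(C)C(=O)C[C@@H]1O[Si](C)(C)C(C)(C)C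
F5 | step 13 | 3-[(1S,4R,6S)-6-[(tert-butyldimethylsilyl)oxy]-4-hydroxy-1,3-dimethylcyclohex-2-en-1-yl]propyl pivalate, OH cis to OTBS | C[C@]1(CCCOC(=O)C(C)(C)C)C=C(C)[C@H](O)C[C@@H]1O[Si](C)(C)C(C)(C)C
F6 | step 13 | ethyl 2-[6-{3-(pivaloyloxy)propyl}-5-[(tert-butyldimethylsilyl)oxy]-2,6-dimethylcyclohex-2-en-1-yl]acetate, CH2CO2Et cis to the 6-methyl and to OTBS | CCOC(=O)C[C@H]1[C@](C)(CCCOC(=O)C(C)(C)C)[C@@H](O[Si](C)(C)C(C)(C)C)CC=C1C
F7 | step 13 | hydroxy ester from desilylation of F6 | CCOC(=O)C[C@H]1[C@](C)(CCCOC(=O)C(C)(C)C)[C@@H](O)CC=C1C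
F8 | step 13 | ethyl 2-[1,3-dimethyl-6-endo-(phenylselanyl)-3-{3-(pivaloyloxy)propyl}-7-oxabicyclo[2.2.1]heptan-2-exo-yl]acetate | CCOC(=O)C[C@H]1[C@](C)(CCCOC(=O)C(C)(C)C)[C@@H]2C[C@H]([Se]c3ccccc3)[C@@]1(C)O2
F9 | step 13 | ethyl 2-[(1R,2S,3S,4S)-1,3-dimethyl-3-{3-(pivaloyloxy)propyl}-7-oxabicyclo[2.2.1]heptan-2-yl]acetate | CCOC(=O)C[C@H]1[C@](C)(CCCOC(=O)C(C)(C)C)[C@@H]2CC[C@@]1(C)O2
F10 | step 13 | 3-[(1R,2S,3S,4S)-1,3-dimethyl-2-(2-oxoethyl)-7-oxabicyclo[2.2.1]heptan-3-yl]propyl pivalate | O=CC[C@H]1[C@](C)(CCCOC(=O)C(C)(C)C)[C@@H]2CC[C@@]1(C)O2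
F11 | step 26 | triethylsilyl ether with a (3R)-4-chloro-3-hydroxy-4-methylpentyl chain on C-3 | C=C[C@@](C)(O[Si](CC)(CC)CC)CC[C@H]1[C@](C)(CC[C@@H](O)C(C)(C)Cl)[C@@H]2CC[C@@]1(C)O2
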